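**Retrosynthetic overview**

1. Numbering used: ring C1 (CH carrying the side chain C2(OAng)–C3–C4(OAc)), C5(Me)=C6, C7, C8(O), C9, C10(Me); lactone C11(=C13H2)–C12(=O)–O–C8. The two rings share the C7–C8 bond: C7 is the γ-carbon of a 2-carboxyallyl unit (C13–C11(C12)=C7) and C8 carries the lactone oxygen, which is the retron of a carbonyl allylation by a 2-(alkoxycarbonyl)allyl metal followed by lactonization.
2. Key disconnection C7–C8: intramolecular CrCl2-mediated allylation of an acyclic C8 aldehyde that bears a (2Z,4Z)-2-(bromomethyl)dienoate. One operation closes the seven-membered ring, then the γ-lactone, installs the exo-methylene group and sets C7 and C8; the angelate and the acetate are carried through the cyclization, so its product is the target.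
3. The dienoate comes from a Z-enal (C7) by addition of an α-aluminated acrylate and SN2' bromination. The Z geometry of the C5=C6 alkene is enforced by a temporary ring, a 4-methyl-5,6-dihydropyran-2-one that ties O2 to C7 (ketene-ylide acylation/intramolecular Wittig) and is opened again by aminolysis.
4. C1 and C2 come from an Evans syn-aldol reaction, C10 from methyl hydrogen (R)-3-methylglutarate.
5. Order of ring formation: temporary δ-lactone (formed in step 8, cleaved in step 9), then carbocycle and γ-lactone together in step 18.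

Key step: step 18

Remarks: TBS = tert-butyldimethylsilyl, PMB = 4-methoxybenzyl, Ang/angelate = (Z)-2-methylbut-2-enoyl/-enoate; 3-[(4-methoxybenzyl)oxy]propanal is taken as a catalogue compound (otherwise two routine steps from propane-1,3-diol).

**Route**

Step 1
Reactants: 1 methyl hydrogen (R)-3-methylglutarate [(3R)-5-methoxy-3-methyl-5-oxopentanoic acid]
Product: 2 methyl (3R)-5-hydroxy-3-methylpentanoate
Conditions: BH3·SMe2, THF, 0 °C to rt; then MeOH
Reagents that add atoms: none
Why: Borane reduces the free carboxylic acid (via the acyloxyborane) much faster than the methyl ester, so the acid carbon becomes C8 at the alcohol level while C10 keeps its R configuration (chemoselective borane reduction).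

Step 2
Reactants: 2 methyl (3R)-5-hydroxy-3-methylpentanoate
Product: 3 methyl (3R)-5-[(tert-butyldimethylsilyl)oxy]-3-methylpentanoate
Conditions: TBSCl, imidazole, DMF, 0 °C to rt
Reagents that add atoms: tert-butyldimethylsilyl chloride, CC(C)(C)[Si](C)(C)Cl
Why: Corey silylation of the primary alcohol is run directly on the crude hydroxy ester, which forestalls its lactonization and gives a C8 protecting group meant to last until step 16.

Step 3
Reactants: 3 methyl (3R)-5-[(tert-butyldimethylsilyl)oxy]-3-methylpentanoate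
Product: 4 (3R)-5-[(tert-butyldimethylsilyl)oxy]-3-methylpentanoic acid
Conditions: LiOH, THF/MeOH/H2O, rt; then 1 M HCl to pH 4, 0 °C
Reagents that add atoms: lithium hydroxide, [Li+].[OH-]
Why: Saponification of the unhindered methyl ester with LiOH should leave the primary TBS ether intact when the acid is liberated at pH 4 in the cold.

Step 4
Reactants: 4 (3R)-5-[(tert-butyldimethylsilyl)oxy]-3-methylpentanoic acid; 5 (R)-4-benzyl-1,3-oxazolidin-2-one
Product: 7 (4R)-4-benzyl-3-{(3R)-5-[(tert-butyldimethylsilyl)oxy]-3-methylpentanoyl}-1,3-oxazolidin-2-one, via mixed pivalic anhydride 6 (not isolated)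
Conditions: PivCl, Et3N, THF, −20 °C; then 5, LiCl, −20 °C to rt
Reagents that add atoms: none
Why: Activation as the mixed pivalic anhydride followed by LiCl/Et3N-mediated N-acylation is the standard way to load an Evans oxazolidinone without touching the C10 centre or the silyl ether.

Step 5
Reactants: 7 (4R)-4-benzyl-3-{(3R)-5-[(tert-butyldimethylsilyl)oxy]-3-methylpentanoyl}-1,3-oxazolidin-2-one; 8 3-[(4-methoxybenzyl)oxy]propanal
Product: 10 (4R)-4-benzyl-3-{(2R,3S)-2-[(2R)-4-(TBSO)butan-2-yl]-3-hydroxy-5-(PMBO)pentanoyl}-1,3-oxazolidin-2-one, via dibutylboron (Z)-enolate 9 (not isolated)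
Conditions: Bu2BOTf, iPr2NEt, CH2Cl2, −78 to 0 °C; 8, −78 to 0 °C; then pH 7 buffer (KH2PO4/K2HPO4), MeOH, 30% H2O2, 0 °C
Reagents that add atoms: none
Why: Evans boron aldol reaction, in which the (Z)-enolate adds to the aldehyde through a Zimmerman–Traxler chair on the face away from the benzyl group and so sets C1 and C2 as the (2R,3S)-syn pair required by the target, the remote C10 centre having little say.

Step 6
Reactants: 10 (4R)-4-benzyl-3-{(2R,3S)-2-[(2R)-4-(TBSO)butan-2-yl]-3-hydroxy-5-(PMBO)pentanoyl}-1,3-oxazolidin-2-one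
Product: 11 (2R,3S)-2-[(2R)-4-(TBSO)butan-2-yl]-3-hydroxy-N-methoxy-N-methyl-5-(PMBO)pentanamide
Conditions: MeONHMe·HCl, AlMe3, CH2Cl2, −20 to 0 °C; aq. potassium sodium tartrate
Reagents that add atoms: N,O-dimethylhydroxylamine hydrochloride, CNOC.Cl
Why: Transamidation of a β-hydroxy imide with the aluminium amide MeClAlN(OMe)Me (the free hydroxyl directs it to the exocyclic carbonyl) should give the Weinreb amide and release the auxiliary without epimerizing C1.

Step 7
Reactants: 11 (2R,3S)-2-[(2R)-4-(TBSO)butan-2-yl]-3-hydroxy-N-methoxy-N-methyl-5-(PMBO)pentanamide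
Product: 12 (3R,4S)-3-[(2R)-4-(TBSO)butan-2-yl]-4-hydroxy-6-(PMBO)hexan-2-one
Conditions: MeMgBr (3 equiv), THF, −78 to 0 °C; then H2O/aq. NH4Cl
Reagents that add atoms: methylmagnesium bromide, C[Mg]Br
Why: Grignard addition to a Weinreb amide stops at the chelated tetrahedral intermediate, so exactly one methyl group (C15) is delivered and the β-hydroxy methyl ketone forms on work-up, the low temperature suppressing retro-aldol cleavage and C1 epimerization.

Step 8
Reactants: 12 (3R,4S)-3-[(2R)-4-(TBSO)butan-2-yl]-4-hydroxy-6-(PMBO)hexan-2-one; 13 (triphenylphosphoranylidene)ketene (Ph3P=C=C=O)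
Product: 15 (5S,6S)-5-[(2R)-4-(TBSO)butan-2-yl]-4-methyl-6-[2-(PMBO)ethyl]-5,6-dihydro-2H-pyran-2-one, via ester ylide 14 (not isolated)
Conditions: toluene, 60 °C then reflux
Reagents that add atoms: none
Why: The C2 hydroxyl adds across the C=C of the ketene ylide to give an ester-stabilized ylide that closes onto the neighbouring methyl ketone in an intramolecular Wittig reaction (Bestmann cascade) under neutral conditions, so no base can eliminate the β-acyloxy ketone, and the six-membered ring forces C1 and C7 to be cis on the new C5=C6 alkene.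

Step 9
Reactants: 15 (5S,6S)-5-[(2R)-4-(TBSO)butan-2-yl]-4-methyl-6-[2-(PMBO)ethyl]-5,6-dihydro-2H-pyran-2-one
Product: 16 (2Z,4S,5S)-4-[(2R)-4-(TBSO)butan-2-yl]-5-hydroxy-N-methoxy-N,3-dimethyl-7-(PMBO)hept-2-enamide
Conditions: MeONHMe·HCl, AlMe3, CH2Cl2, 0 °C; aq. potassium sodium tartrate; used at once
Reagents that add atoms: N,O-dimethylhydroxylamine hydrochloride, CNOC.Cl
Why: Weinreb aminolysis of the lactone opens the temporary ring at the acyl–oxygen bond without touching the β,β-disubstituted alkene, which therefore keeps the Z geometry that the ring imposed, and frees the C2 hydroxyl.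

Step 10
Reactants: 16 (2Z,4S,5S)-4-[(2R)-4-(TBSO)butan-2-yl]-5-hydroxy-N-methoxy-N,3-dimethyl-7-(PMBO)hept-2-enamide; 17 angelic acid [(Z)-2-methylbut-2-enoic acid]
Product: 19 (3S,4S,5Z)-4-[(2R)-4-(TBSO)butan-2-yl]-7-[methoxy(methyl)amino]-5-methyl-7-oxo-1-(PMBO)hept-5-en-3-yl angelate, via angelic 2,4,6-trichlorobenzoic anhydride 18 (not isolated)
Conditions: 17, 2,4,6-Cl3C6H2COCl, Et3N, toluene, rt; then 16, toluene, 70 °C
Reagents that add atoms: none
Why: Esterification through the preformed mixed anhydride in warm toluene without DMAP (Yamaguchi-type protocol used for angelates) should acylate the hindered C2 hydroxyl while avoiding the nucleophile-induced isomerization of the angeloyl group to the tigloyl group.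

Step 11
Reactants: 19 (3S,4S,5Z)-4-[(2R)-4-(TBSO)butan-2-yl]-7-[methoxy(methyl)amino]-5-methyl-7-oxo-1-(PMBO)hept-5-en-3-yl angelate
Product: 20 (3S,4S,5Z)-4-[(2R)-4-(TBSO)butan-2-yl]-1-hydroxy-7-[methoxy(methyl)amino]-5-methyl-7-oxohept-5-en-3-yl angelate
Conditions: DDQ, CH2Cl2/pH 7 buffer (KH2PO4/K2HPO4) 10:1, 0 °C
Reagents that add atoms: none
Why: Oxidative cleavage of the electron-rich PMB ether with DDQ in buffered wet dichloromethane should leave the silyl ether, the angelate and the electron-poor enamide untouched.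

Step 12
Reactants: 20 (3S,4S,5Z)-4-[(2R)-4-(TBSO)butan-2-yl]-1-hydroxy-7-[methoxy(methyl)amino]-5-methyl-7-oxohept-5-en-3-yl angelate
Product: 21 (3S,4S,5Z)-1-acetoxy-4-[(2R)-4-(TBSO)butan-2-yl]-7-[methoxy(methyl)amino]-5-methyl-7-oxohept-5-en-3-yl angelate
Conditions: Ac2O, pyridine, DMAP (cat.), CH2Cl2, 0 °C
Reagents that add atoms: acetic anhydride, CC(=O)OC(C)=O
Why: Acetylation of the primary C4 alcohol is fast at 0 °C and is done at once, so that the angelate has no time to migrate from the secondary to the primary oxygen.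

Step 13
Reactants: 21 (3S,4S,5Z)-1-acetoxy-4-[(2R)-4-(TBSO)butan-2-yl]-7-[methoxy(methyl)amino]-5-methyl-7-oxohept-5-en-3-yl angelate
Product: 22 (3S,4S,5Z)-1-acetoxy-4-[(2R)-4-(TBSO)butan-2-yl]-5-methyl-7-oxohept-5-en-3-yl angelate (Z-enal)
Conditions: Cp2Zr(H)Cl (1.5 equiv), THF, rt, short reaction time
Reagents that add atoms: none
Why: Cp2Zr(H)Cl (Schwartz reagent) hydrozirconates the amide carbonyl to a zirconated N,O-hemiaminal that collapses to the aldehyde on work-up, a reduction known to spare esters, so the Z-enal should form without over-reduction and without acid or base that could isomerize it.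

Step 14
Reactants: 22 (3S,4S,5Z)-1-acetoxy-4-[(2R)-4-(TBSO)butan-2-yl]-5-methyl-7-oxohept-5-en-3-yl angelate; 23 methyl propiolate
Product: 25 methyl (4Z,6S,7S)-9-acetoxy-7-(angeloyloxy)-6-[(2R)-4-(TBSO)butan-2-yl]-3-hydroxy-5-methyl-2-methylidenenon-4-enoate (both C3 epimers), via α-aluminated acrylate 24 (not isolated)
Conditions: 23, iBu2AlH, NMO, THF, 0 °C; then 22, 0 °C to rt
Reagents that add atoms: none
Why: Hydroalumination of methyl propiolate by the iBu2AlH–NMO complex gives CH2=C(CO2Me)AliBu2, which adds 1,2 to the enal as an aluminium-based Morita–Baylis–Hillman surrogate, and the new carbinol centre at C7 is inconsequential because it is lost in step 15.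

Step 15
Reactants: 25 methyl (4Z,6S,7S)-9-acetoxy-7-(angeloyloxy)-6-[(2R)-4-(TBSO)butan-2-yl]-3-hydroxy-5-methyl-2-methylidenenon-4-enoate
Product: 26 methyl (2Z,4Z,6S,7S)-9-acetoxy-7-(angeloyloxy)-2-(bromomethyl)-6-[(2R)-4-(TBSO)butan-2-yl]-5-methylnona-2,4-dienoate
Conditions: NBS, Me2S, CH2Cl2, −20 to 0 °C
Reagents that add atoms: N-bromosuccinimide, O=C1CCC(=O)N1Br
Why: The Corey–Kim-type sulfonium reagent activates the doubly allylic hydroxyl and bromide then attacks the terminal methylene in SN2' fashion to give the conjugated (2Z)-2-(bromomethyl)dienoate, the usual outcome for Morita–Baylis–Hillman alcohols, under near-neutral conditions that should keep the TBS ether and the C5=C6 geometry.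

Step 16
Reactants: 26 methyl (2Z,4Z,6S,7S)-9-acetoxy-7-(angeloyloxy)-2-(bromomethyl)-6-[(2R)-4-(TBSO)butan-2-yl]-5-methylnona-2,4-dienoate
Product: 27 methyl (2Z,4Z,6S,7S)-9-acetoxy-7-(angeloyloxy)-2-(bromomethyl)-6-[(2R)-4-hydroxybutan-2-yl]-5-methylnona-2,4-dienoate
Conditions: 48% aq. HF, MeCN, 0 °C
Reagents that add atoms: none
Why: Aqueous HF in acetonitrile removes a primary TBS ether in the cold without any nucleophilic base or amine that could displace the allylic bromide.

Step 17
Reactants: 27 methyl (2Z,4Z,6S,7S)-9-acetoxy-7-(angeloyloxy)-2-(bromomethyl)-6-[(2R)-4-hydroxybutan-2-yl]-5-methylnona-2,4-dienoate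
Product: 28 methyl (2Z,4Z,6S,7S)-9-acetoxy-7-(angeloyloxy)-2-(bromomethyl)-5-methyl-6-[(2R)-4-oxobutan-2-yl]nona-2,4-dienoate
Conditions: Dess–Martin periodinane, NaHCO3, CH2Cl2, 0 °C to rt
Reagents that add atoms: none
Why: Buffered Dess–Martin oxidation converts the primary alcohol to the C8 aldehyde under neutral conditions compatible with the allylic bromide and the three esters.

Step 18
Reactants: 28 methyl (2Z,4Z,6S,7S)-9-acetoxy-7-(angeloyloxy)-2-(bromomethyl)-5-methyl-6-[(2R)-4-oxobutan-2-yl]nona-2,4-dienoate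
Product: 31 (1S)-3-acetoxy-1-[(3aR,6S,7R,8aR)-5,7-dimethyl-3-methylidene-2-oxo-3,3a,6,7,8,8a-hexahydro-2H-cyclohepta[b]furan-6-yl]propyl angelate (CNP0163960.1), via allylchromium dichloride 29 (not isolated), via dichlorochromium alkoxide 30 (not isolated)
Conditions: CrCl2 (5 equiv), THF, rt, 28 added by syringe pump (final about 3 mM); then aq. NH4Cl/1 M HCl
Reagents that add atoms: none
Why: CrCl2 (divalent chromium) reduces the allylic bromide in two one-electron steps to the C13-bound 2-(methoxycarbonyl)pentadienyl chromium species 29 (trivalent chromium), whose γ-carbon C7 adds to the tethered C8 aldehyde through a closed six-membered chair with transposition of the double bond to C11=C13, and the chromium alkoxide 30 then attacks the C12 methyl ester. The closest known reaction type is the intramolecular Nozaki–Hiyama/Barbier allylation–lactonization of aldehydes carrying a 2-(bromomethyl)alk-2-enoate, which is established for cis-fused α-methylene-γ-butyrolactones on five- to eight-membered carbocycles. The seven-membered carbocycle closes by a 7-exo-trig carbonyl addition in which the Z C5=C6 alkene becomes the cis ring alkene, and the lactone closes by 5-exo-trig O-acylation with loss of methanol. The cis relation of C7 and C8 follows from the chair, in which C6 is axial on the (Z)-allyl unit and C9 equatorial on the aldehyde, the only arrangement that lets the tether bridge the two carbons. The absolute sense follows from C10: in this chair the chromium-bound oxygen is pseudoaxial on the forming ring and avoids a syn-axial C10 methyl, so the tether should react with the C10 methyl and the trans C1 side chain pseudoequatorial, which places O8 trans to the C10 methyl and C11 cis to the C1 side chain. The step needs γ- over α- and ε-attack and cyclization over oligomerization; the first is secured by the six-membered cyclic transition state (ε-attack at C5 would need an eight-membered one and build a quaternary centre), the second by slow addition at high dilution, and only the (4Z)-diene can reach the aldehyde, so E isomers formed by metallotropic shifts are not funneled into the ring.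

**Compound list**

1 | methyl hydrogen (R)-3-methylglutarate | OC(=O)C[C@@H](C)CC(=O)OC | starting material
2 | methyl (3R)-5-hydroxy-3-methylpentanoate | OCC[C@@H](C)CC(=O)OC | intermediate
3 | methyl (3R)-5-[(tert-butyldimethylsilyl)oxy]-3-methylpentanoate | CC(C)(C)[Si](C)(C)OCC[C@@H](C)CC(=O)OC | intermediate
4 | (3R)-5-[(tert-butyldimethylsilyl)oxy]-3-methylpentanoic acid | CC(C)(C)[Si](C)(C)OCC[C@@H](C)CC(=O)O | intermediate
5 | (R)-4-benzyl-1,3-oxazolidin-2-one | O=C1N[C@H](Cc2ccccc2)CO1 | starting material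
6 | mixed anhydride of 4 with pivalic acid | CC(C)(C)[Si](C)(C)OCC[C@@H](C)CC(=O)OC(=O)C(C)(C)C | intermediate
7 | (4R)-4-benzyl-3-{(3R)-5-[(tert-butyldimethylsilyl)oxy]-3-methylpentanoyl}-1,3-oxazolidin-2-one | CC(C)(C)[Si](C)(C)OCC[C@@H](C)CC(=O)N1[C@H](Cc2ccccc2)COC1=O | intermediate
8 | 3-[(4-methoxybenzyl)oxy]propanal | O=CCCOCc1ccc(OC)cc1 | starting material
9 | dibutylboron (Z)-enolate of 7 | CC(C)(C)[Si](C)(C)OCC[C@@H](C)/C=C(\OB(CCCC)CCCC)N1[C@H](Cc2ccccc2)COC1=O | intermediate
10 | (4R)-4-benzyl-3-{(2R,3S)-2-[(2R)-4-(TBSO)butan-2-yl]-3-hydroxy-5-(PMBO)pentanoyl}-1,3-oxazolidin-2-one (syn-aldol) | CC(C)(C)[Si](C)(C)OCC[C@@H](C)[C@H]([C@H](CCOCc1ccc(OC)cc1)O)C(=O)N1[C@H](Cc2ccccc2)COC1=O | intermediate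
11 | (2R,3S)-2-[(2R)-4-(TBSO)butan-2-yl]-3-hydroxy-N-methoxy-N-methyl-5-(PMBO)pentanamide | CC(C)(C)[Si](C)(C)OCC[C@@H](C)[C@H]([C@H](CCOCc1ccc(OC)cc1)O)C(=O)N(C)OC | intermediate
12 | (3R,4S)-3-[(2R)-4-(TBSO)butan-2-yl]-4-hydroxy-6-(PMBO)hexan-2-one | CC(C)(C)[Si](C)(C)OCC[C@@H](C)[C@H]([C@H](CCOCc1ccc(OC)cc1)O)C(C)=O | intermediate
13 | (triphenylphosphoranylidene)ketene | O=C=C=P(c1ccccc1)(c1ccccc1)c1ccccc1 | starting material
14 | (triphenylphosphoranylidene)acetate ester of 12 at O2 (ester ylide) | CC(C)(C)[Si](C)(C)OCC[C@@H](C)[C@H]([C@H](CCOCc1ccc(OC)cc1)OC(=O)C=P(c1ccccc1)(c1ccccc1)c1ccccc1)C(C)=O | intermediate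
15 | (5S,6S)-5-[(2R)-4-(TBSO)butan-2-yl]-4-methyl-6-[2-(PMBO)ethyl]-5,6-dihydro-2H-pyran-2-one | CC(C)(C)[Si](C)(C)OCC[C@@H](C)[C@@H]1[C@H](CCOCc2ccc(OC)cc2)OC(=O)C=C1C | intermediate
16 | (2Z,4S,5S)-4-[(2R)-4-(TBSO)butan-2-yl]-5-hydroxy-N-methoxy-N,3-dimethyl-7-(PMBO)hept-2-enamide | CC(C)(C)[Si](C)(C)OCC[C@@H](C)[C@H]([C@H](CCOCc1ccc(OC)cc1)O)/C(C)=C\C(=O)N(C)OC | intermediate
17 | angelic acid, (Z)-2-methylbut-2-enoic acid | C/C=C(/C)C(=O)O | starting material
18 | angelic 2,4,6-trichlorobenzoic anhydride | C/C=C(/C)C(=O)OC(=O)c1c(Cl)cc(Cl)cc1Cl | intermediate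
19 | (3S,4S,5Z)-4-[(2R)-4-(TBSO)butan-2-yl]-7-[methoxy(methyl)amino]-5-methyl-7-oxo-1-(PMBO)hept-5-en-3-yl angelate | CC(C)(C)[Si](C)(C)OCC[C@@H](C)[C@H]([C@H](CCOCc1ccc(OC)cc1)OC(=O)/C(C)=C\C)/C(C)=C\C(=O)N(C)OC | intermediate
20 | (3S,4S,5Z)-4-[(2R)-4-(TBSO)butan-2-yl]-1-hydroxy-7-[methoxy(methyl)amino]-5-methyl-7-oxohept-5-en-3-yl angelate | CC(C)(C)[Si](C)(C)OCC[C@@H](C)[C@H]([C@H](CCO)OC(=O)/C(C)=C\C)/C(C)=C\C(=O)N(C)OC | intermediate
21 | (3S,4S,5Z)-1-acetoxy-4-[(2R)-4-(TBSO)butan-2-yl]-7-[methoxy(methyl)amino]-5-methyl-7-oxohept-5-en-3-yl angelate | CC(C)(C)[Si](C)(C)OCC[C@@H](C)[C@H]([C@H](CCOC(C)=O)OC(=O)/C(C)=C\C)/C(C)=C\C(=O)N(C)OC | intermediate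
22 | (3S,4S,5Z)-1-acetoxy-4-[(2R)-4-(TBSO)butan-2-yl]-5-methyl-7-oxohept-5-en-3-yl angelate (Z-enal) | CC(C)(C)[Si](C)(C)OCC[C@@H](C)[C@H]([C@H](CCOC(C)=O)OC(=O)/C(C)=C\C)/C(C)=C\C=O | intermediate
23 | methyl propiolate | C#CC(=O)OC | starting material
24 | [1-(methoxycarbonyl)vinyl]diisobutylaluminium | C=C(C(=O)OC)[Al](CC(C)C)CC(C)C | intermediate
25 | methyl (4Z,6S,7S)-9-acetoxy-7-(angeloyloxy)-6-[(2R)-4-(TBSO)butan-2-yl]-3-hydroxy-5-methyl-2-methylidenenon-4-enoate (C3 epimers) | CC(C)(C)[Si](C)(C)OCC[C@@H](C)[C@H]([C@H](CCOC(C)=O)OC(=O)/C(C)=C\C)/C(C)=C\C(O)C(=C)C(=O)OC | intermediate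
26 | methyl (2Z,4Z,6S,7S)-9-acetoxy-7-(angeloyloxy)-2-(bromomethyl)-6-[(2R)-4-(TBSO)butan-2-yl]-5-methylnona-2,4-dienoate | CC(C)(C)[Si](C)(C)OCC[C@@H](C)[C@H]([C@H](CCOC(C)=O)OC(=O)/C(C)=C\C)/C(C)=C\C=C(/CBr)C(=O)OC | intermediate
27 | methyl (2Z,4Z,6S,7S)-9-acetoxy-7-(angeloyloxy)-2-(bromomethyl)-6-[(2R)-4-hydroxybutan-2-yl]-5-methylnona-2,4-dienoate | OCC[C@@H](C)[C@H]([C@H](CCOC(C)=O)OC(=O)/C(C)=C\C)/C(C)=C\C=C(/CBr)C(=O)OC | intermediate
28 | methyl (2Z,4Z,6S,7S)-9-acetoxy-7-(angeloyloxy)-2-(bromomethyl)-5-methyl-6-[(2R)-4-oxobutan-2-yl]nona-2,4-dienoate | O=CC[C@@H](C)[C@H]([C@H](CCOC(C)=O)OC(=O)/C(C)=C\C)/C(C)=C\C=C(/CBr)C(=O)OC | intermediate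
29 | allylchromium dichloride from 28 (CrCl2 group on C13) | O=CC[C@@H](C)[C@H]([C@H](CCOC(C)=O)OC(=O)/C(C)=C\C)/C(C)=C\C=C(/C[Cr](Cl)Cl)C(=O)OC | intermediate
30 | dichlorochromium alkoxide of the ring-closed cis hydroxy ester (C7–C8 formed, C11=C13, C12 methyl ester) | Cl[Cr](Cl)O[C@@H]1C[C@@H](C)[C@H]([C@H](CCOC(C)=O)OC(=O)/C(C)=C\C)C(C)=C[C@@H]1C(=C)C(=O)OC | intermediate
31 | (1S)-3-acetoxy-1-[(3aR,6S,7R,8aR)-5,7-dimethyl-3-methylidene-2-oxo-3,3a,6,7,8,8a-hexahydro-2H-cyclohepta[b]furan-6-yl]propyl angelate (CNP0163960.1) | C=C1C(=O)O[C@@H]2C[C@@H](C)[C@H]([C@H](CCOC(C)=O)OC(=O)/C(C)=C\C)C(C)=C[C@H]12 | target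

**Step count and risks**

Total step count: 18. Longest linear sequence: 18 steps (1 to 31); the partners 5, 8, 13, 17 and 23 are purchased.

Steps most likely to fail:

Step 18. What may go wrong is poor facial selectivity with respect to C10 and C1: the gain from avoiding the syn-axial C10 methyl/O–Cr contact has to outweigh the allylic 1,2-strain between the pseudoequatorial C1 side chain and the C5 methyl. Attack through the ε-carbon C5 or oligomerization are further risks. The fallback replaces the closed chromium chair by an open-transition-state Hosomi–Sakurai cyclization and sets out from Z-enal 22. A Wittig reaction with methyl 2-(triphenylphosphoranylidene)-3-(trimethylsilyl)propanoate (toluene, 80 °C) would give the allylsilane methyl (2Z,4Z,6S,7S)-9-acetoxy-7-(angeloyloxy)-6-[(2R)-4-(TBSO)butan-2-yl]-5-methyl-2-[(trimethylsilyl)methyl]nona-2,4-dienoate F1. Aq. HF in MeCN would give the C8 alcohol F2, and Dess–Martin oxidation the allylsilane aldehyde F3. F3 would then be cyclized with TBAF in THF or with BF3·OEt2 in CH2Cl2 at −78 °C, with acid-promoted lactonization, and the fallback comes back to the route at 31.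

Step 10. What may go wrong is re-lactonization of the Z-hydroxy amide to 15 during the thermal acylation, together with Z-to-E isomerization of the activated angeloyl unit. The fallback opens the temporary ring reductively, so that no acyl group is left to lactonize, and sets out from lactone 15. iBu2AlH (CH2Cl2, −78 to 0 °C) would give the (2Z)-ene-1,5-diol F4. TESCl/imidazole at −78 °C would silylate only the primary allylic hydroxyl, giving the mono-triethylsilyl ether F5. The C2 hydroxyl would be acylated under the conditions of step 10 to the angelate F6. DDQ would free the C4 alcohol F7, and Ac2O/pyridine would give the acetate F8. Swern oxidation (oxalyl chloride, DMSO, Et3N, −78 to −20 °C), which cleaves and oxidizes a primary allylic triethylsilyl ether directly while a TBS ether survives, would then deliver the enal, and the fallback comes back to the route at 22.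

Step 15. What may go wrong is loss of regio- and geometric integrity during the SN2' bromination (ionization of the doubly allylic alcohol, bromide attack at C5, E/Z scrambling) and decomposition of the dienyl bromide on handling. The fallback avoids the bromide altogether and sets out from alcohol 25. Ac2O/DMAP would give the allylic acetate F9, aq. HF in MeCN the C8 alcohol F10 and Dess–Martin oxidation the aldehyde F11. Pd(PPh3)4 (catalytic zerovalent palladium) with InI in THF would then ionize the allylic acetate to the π-allyl complex of divalent palladium and transmetalate it to the allylindium species (trivalent indium), the same C13-metalated pentadienyl nucleophile as in step 18. This would add to the aldehyde through the chair transition state and lactonize, so the fallback comes back to the route at 31.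

Further compounds
F1 | step 18 | methyl (2Z,4Z,6S,7S)-9-acetoxy-7-(angeloyloxy)-6-[(2R)-4-(TBSO)butan-2-yl]-5-methyl-2-[(trimethylsilyl)methyl]nona-2,4-dienoate | CC(C)(C)[Si](C)(C)OCC[C@@H](C)[C@H]([C@H](CCOC(C)=O)OC(=O)/C(C)=C\C)/C(C)=C\C=C(/C[Si](C)(C)C)C(=O)OC
F2 | step 18 | methyl (2Z,4Z,6S,7S)-9-acetoxy-7-(angeloyloxy)-6-[(2R)-4-hydroxybutan-2-yl]-5-methyl-2-[(trimethylsilyl)methyl]nona-2,4-dienoate | OCC[C@@H](C)[C@H]([C@H](CCOC(C)=O)OC(=O)/C(C)=C\C)/C(C)=C\C=C(/C[Si](C)(C)C)C(=O)OC
F3 | step 18 | methyl (2Z,4Z,6S,7S)-9-acetoxy-7-(angeloyloxy)-5-methyl-6-[(2R)-4-oxobutan-2-yl]-2-[(trimethylsilyl)methyl]nona-2,4-dienoate | O=CC[C@@H](C)[C@H]([C@H](CCOC(C)=O)OC(=O)/C(C)=C\C)/C(C)=C\C=C(/C[Si](C)(C)C)C(=O)OC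
F4 | step 10 | (2Z,4S,5S)-4-[(2R)-4-(TBSO)butan-2-yl]-3-methyl-7-(PMBO)hept-2-ene-1,5-diol | CC(C)(C)[Si](C)(C)OCC[C@@H](C)[C@H]([C@H](CCOCc1ccc(OC)cc1)O)/C(C)=C\CO
F5 | step 10 | (3S,4S,5Z)-4-[(2R)-4-(TBSO)butan-2-yl]-5-methyl-1-(PMBO)-7-[(triethylsilyl)oxy]hept-5-en-3-ol | CC(C)(C)[Si](C)(C)OCC[C@@H](C)[C@H]([C@H](CCOCc1ccc(OC)cc1)O)/C(C)=C\CO[Si](CC)(CC)CC
F6 | step 10 | (3S,4S,5Z)-4-[(2R)-4-(TBSO)butan-2-yl]-5-methyl-1-(PMBO)-7-[(triethylsilyl)oxy]hept-5-en-3-yl angelate | CC(C)(C)[Si](C)(C)OCC[C@@H](C)[C@H]([C@H](CCOCc1ccc(OC)cc1)OC(=O)/C(C)=C\C)/C(C)=C\CO[Si](CC)(CC)CC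
F7 | step 10 | (3S,4S,5Z)-4-[(2R)-4-(TBSO)butan-2-yl]-1-hydroxy-5-methyl-7-[(triethylsilyl)oxy]hept-5-en-3-yl angelate | CC(C)(C)[Si](C)(C)OCC[C@@H](C)[C@H]([C@H](CCO)OC(=O)/C(C)=C\C)/C(C)=C\CO[Si](CC)(CC)CC
F8 | step 10 | (3S,4S,5Z)-1-acetoxy-4-[(2R)-4-(TBSO)butan-2-yl]-5-methyl-7-[(triethylsilyl)oxy]hept-5-en-3-yl angelate | CC(C)(C)[Si](C)(C)OCC[C@@H](C)[C@H]([C@H](CCOC(C)=O)OC(=O)/C(C)=C\C)/C(C)=C\CO[Si](CC)(CC)CC
F9 | step 15 | methyl (4Z,6S,7S)-3,9-diacetoxy-7-(angeloyloxy)-6-[(2R)-4-(TBSO)butan-2-yl]-5-methyl-2-methylidenenon-4-enoate | CC(C)(C)[Si](C)(C)OCC[C@@H](C)[C@H]([C@H](CCOC(C)=O)OC(=O)/C(C)=C\C)/C(C)=C\C(OC(C)=O)C(=C)C(=O)OC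
F10 | step 15 | methyl (4Z,6S,7S)-3,9-diacetoxy-7-(angeloyloxy)-6-[(2R)-4-hydroxybutan-2-yl]-5-methyl-2-methylidenenon-4-enoate | OCC[C@@H](C)[C@H]([C@H](CCOC(C)=O)OC(=O)/C(C)=C\C)/C(C)=C\C(OC(C)=O)C(=C)C(=O)OC
F11 | step 15 | methyl (4Z,6S,7S)-3,9-diacetoxy-7-(angeloyloxy)-5-methyl-2-methylidene-6-[(2R)-4-oxobutan-2-yl]non-4-enoate | O=CC[C@@H](C)[C@H]([C@H](CCOC(C)=O)OC(=O)/C(C)=C\C)/C(C)=C\C(OC(C)=O)C(=C)C(=O)OC
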